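Assumption: the tricycle is numbered as tricyclo[5.4.0.0^{2,8}]undecane (C-1 to C-11), and the target is read as the 3-angelate [(2Z)-2-methylbut-2-enoate], 4-isovalerate, 5-ol with (1R,2R,3S,4S,5S,7S,8R) configuration.

**Retrosynthetic overview**
1. Target ⇒ triol enone 25 by two regioselective acylations (C-4 OH first, then C-3 OH; the axial C-5 OH next to the gem-dimethyl carbon stays free).
2. 25 ⇒ tricycle 21: the enone comes from the C-11 silyl ether (desilylation, oxidation, dehydrogenation).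
3. Key step, 21 ⇒ 18: the seven-membered ring is closed at C-6–C-7. A tertiary C-6 radical (a carbanion equivalent made from an isopropenyl group by Fe–H hydrogen-atom transfer) adds to the tosylhydrazone carbon of the cyclobutanone, and loss of N2 leaves C-7–H.
4. 18 ⇒ acyclic amide 15 by an intramolecular keteniminium–alkene [2+2], which forms the four- and six-membered rings together; the allylic OTES group sets the face.
5. 15 ⇒ enal 9 + ketone 12 (syn-aldol, then 1,3-anti reduction for the three carbinols); 9 ⇒ (R)-citronellic acid (amide, ozonolysis, D-proline α-aminoxylation/Wittig). Ring order: four- and six-membered rings first, seven-membered ring last.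

**Route**

Step 1
Reactants: 1 (R)-citronellic acid [(3R)-3,7-dimethyloct-6-enoic acid]
Product: 3 1-[(3R)-3,7-dimethyloct-6-enoyl]pyrrolidine, via acid chloride 2 (not isolated)
Conditions: (COCl)2, cat. DMF, CH2Cl2, 0 °C to rt; then pyrrolidine, Et3N, 0 °C
Reagents that add atoms: pyrrolidine, C1CCNC1
Why: Acid chloride formation and amidation give the tertiary amide needed later for keteniminium generation, and the chiral-pool C-3 stereocenter is not touched.

Step 2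
Reactants: 3 1-[(3R)-3,7-dimethyloct-6-enoyl]pyrrolidine
Product: 4 (4R)-4-methyl-6-oxo-6-(pyrrolidin-1-yl)hexanal
Conditions: O3, CH2Cl2, −78 °C; then Me2S, −78 °C to rt
Reagents that add atoms: ozone, [O-][O+]=O
Why: Ozonolysis with reductive work-up cleaves the only C=C bond, and the amide is inert.

Step 3
Reactants: 4 (4R)-4-methyl-6-oxo-6-(pyrrolidin-1-yl)hexanal; 5 2-(triphenylphosphoranylidene)propanal
Product: 7 (2E,4S,6R)-4-(anilinooxy)-2,6-dimethyl-8-oxo-8-(pyrrolidin-1-yl)oct-2-enal, via aminooxy aldehyde 6 (not isolated)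
Conditions: D-proline (20 mol %), PhNO, CHCl3, 4 °C; then 5, 0 °C to rt
Reagents that add atoms: nitrosobenzene, O=Nc1ccccc1
Why: Proline-catalysed α-aminoxylation (O-selective nitroso aldol through the anti-enamine, acid-directed) with D-proline gives the (S)-α-oxygenated aldehyde, which is trapped at once by Wittig olefination with the stabilised ylide to give the E-trisubstituted enal.

Step 4
Reactants: 7 (2E,4S,6R)-4-(anilinooxy)-2,6-dimethyl-8-oxo-8-(pyrrolidin-1-yl)oct-2-enal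
Product: 8 (2E,4S,6R)-4-hydroxy-2,6-dimethyl-8-oxo-8-(pyrrolidin-1-yl)oct-2-enal
Conditions: CuSO4·5H2O (30 mol %), MeOH, 0 °C
Reagents that add atoms: none
Why: Divalent copper catalyses N–O bond cleavage of the O-alkyl-N-phenylhydroxylamine and frees the allylic alcohol without affecting the enal or the stereocenter.

Step 5
Reactants: 8 (2E,4S,6R)-4-hydroxy-2,6-dimethyl-8-oxo-8-(pyrrolidin-1-yl)oct-2-enal
Product: 9 (2E,4S,6R)-2,6-dimethyl-8-oxo-8-(pyrrolidin-1-yl)-4-(triethylsilyloxy)oct-2-enal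
Conditions: TESCl, imidazole, CH2Cl2, 0 °C
Reagents that add atoms: chlorotriethylsilane, CC[Si](Cl)(CC)CC
Why: Standard silylation; TES is chosen because it can later be cleaved and oxidised in the presence of TBS ethers.

Step 6
Reactants: 10 2-(tert-butyldimethylsilyloxy)-N-methoxy-N-methylacetamide; 11 isopropenylmagnesium bromide
Product: 12 1-(tert-butyldimethylsilyloxy)-3-methylbut-3-en-2-one
Conditions: THF, −78 to 0 °C; aq. NH4Cl
Reagents that add atoms: none
Why: Weinreb ketone synthesis; the chelated tetrahedral intermediate prevents over-addition.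

Step 7
Reactants: 9 (2E,4S,6R)-2,6-dimethyl-8-oxo-8-(pyrrolidin-1-yl)-4-(triethylsilyloxy)oct-2-enal; 12 1-(tert-butyldimethylsilyloxy)-3-methylbut-3-en-2-one
Product: 13 1-[(3R,5S,6E,8S,9R)-9-(tert-butyldimethylsilyloxy)-8-hydroxy-3,7,11-trimethyl-10-oxo-5-(triethylsilyloxy)dodeca-6,11-dienoyl]pyrrolidine
Conditions: 12, (+)-Ipc2BOTf, iPr2NEt, CH2Cl2, −78 °C; then 9, −78 to −20 °C; H2O2, MeOH, pH 7 buffer
Reagents that add atoms: none
Why: Paterson aldol: the Z-boron enolate of the α-silyloxy ketone (only one enolisable position) reacts through a chair Zimmerman–Traxler transition state to give the 8,9-syn adduct, and the isopinocampheyl ligands (antipode chosen for Re-face attack on the aldehyde) set 8S,9R.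

Step 8
Reactants: 13 (aldol adduct)
Product: 14 1-[(3R,5S,6E,8S,9S,10S)-9-(tert-butyldimethylsilyloxy)-8,10-dihydroxy-3,7,11-trimethyl-5-(triethylsilyloxy)dodeca-6,11-dienoyl]pyrrolidine
Conditions: Me4NBH(OAc)3, MeCN/AcOH, −30 °C
Reagents that add atoms: none
Why: Evans–Saksena reduction: intramolecular hydride delivery from the C-8 alkoxyborohydride through a chair transition state gives the 8,10-anti diol (10S), which makes the 9,10 relation erythro.

Step 9
Reactants: 14 (anti-diol)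
Product: 15 1-[(3R,5S,6E,8S,9S,10S)-8,9,10-tris(tert-butyldimethylsilyloxy)-3,7,11-trimethyl-5-(triethylsilyloxy)dodeca-6,11-dienoyl]pyrrolidine
Conditions: TBSOTf, 2,6-lutidine, CH2Cl2, −78 to 0 °C
Reagents that add atoms: tert-butyldimethylsilyl trifluoromethanesulfonate, CC(C)(C)[Si](C)(C)OS(=O)(=O)C(F)(F)F
Why: The silyl triflate silylates both hindered secondary alcohols while the TES ether stays.

Step 10
Reactants: 15 (tris-TBS amide)
Product: 18 (1R,2S,4R,5R,7R)-4,7-dimethyl-2-(triethylsilyloxy)-7-[(1S,2S,3S)-1,2,3-tris(tert-butyldimethylsilyloxy)-4-methylpent-4-en-1-yl]bicyclo[3.1.1]heptan-6-one, via keteniminium triflate 16 (not isolated), via cyclobutaniminium triflate 17 (not isolated)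
Conditions: Tf2O, 2,4,6-collidine, ClCH2CH2Cl, −20 to 80 °C; then H2O, 60 °C
Reagents that add atoms: water, O
Why: Ghosez keteniminium–alkene [2+2] (intramolecular): the iminium carbon attacks the CH end of the E-trisubstituted alkene anti to the allylic OTES group (A(1,3) strain holds the C-5–H next to the vinylic methyl; the C-3 methyl sits equatorial), the tertiary cationic end closes onto the α-carbon to give the bridged bicycle, and suprafacial addition puts the alkene methyl syn to the three-carbon bridge and the oxygenated chain on the face of the new carbonyl.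

Step 11
Reactants: 18 (bicyclic cyclobutanone)
Product: 21 (1R,2R,3S,4S,5S,7S,8S,9R,11S)-3,4,5-tris(tert-butyldimethylsilyloxy)-2,6,6,9-tetramethyl-11-(triethylsilyloxy)tricyclo[5.4.0.0^{2,8}]undecane, via tosylhydrazone 19 (not isolated), via sulfonylhydrazide 20 (not isolated)
Conditions: TsNHNH2, EtOH/THF, 40 °C; then Fe(acac)3 (50 mol %), PhSiH3, 60 °C; then Et3N, 80 °C
Reagents that add atoms: none
Why: Proposed new method: Fe–H hydrogen-atom transfer to the isopropenyl group gives the tertiary C-6 radical (a nucleophilic centre at the carbon that is otherwise the cationic end of the alkene), which adds 7-exo to the electrophilic hydrazone carbon held 1,3 across the cyclobutane on the same face, so the C-7 configuration is dictated by the tether; the N-radical is reduced and Et3N-promoted loss of sulfinate gives a diazene that extrudes N2 to leave C-7–H; the closest known reaction type is the Fe(acac)3/PhSiH3 reductive radical alkylation of unactivated alkenes with N-sulfonylhydrazones (intermolecular and five- or six-membered ring closures).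

Step 12
Reactants: 21 (saturated tricycle)
Product: 24 (1R,2R,3S,4S,5S,7S,8R)-3,4,5-tris(tert-butyldimethylsilyloxy)-2,6,6,9-tetramethyltricyclo[5.4.0.0^{2,8}]undec-9-en-11-one, via C-11 alcohol 22 (not isolated), via saturated ketone 23 (not isolated)
Conditions: IBX, DMSO, rt; then IBX, 4-methoxypyridine N-oxide, DMSO, rt
Reagents that add atoms: none
Why: IBX in DMSO cleaves the TES ether in preference to TBS ethers and oxidises the alcohol, and IBX dehydrogenation of the ketone can only go toward C-10 because C-1 is a bridgehead, which gives the conjugated enone and removes the C-9 stereocenter.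

Step 13
Reactants: 24 (tris-TBS enone)
Product: 25 (1R,2R,3S,4S,5S,7S,8R)-3,4,5-trihydroxy-2,6,6,9-tetramethyltricyclo[5.4.0.0^{2,8}]undec-9-en-11-one
Conditions: HF·pyridine, pyridine, THF, 0 to 40 °C
Reagents that add atoms: none
Why: Buffered fluoride desilylation removes the three TBS groups and leaves the enone and the cyclobutane intact.

Step 14
Reactants: 25 (triol enone); 26 3-methylbutanoyl chloride
Product: 27 (1R,2R,3S,4S,5S,7S,8R)-3,5-dihydroxy-2,6,6,9-tetramethyl-11-oxotricyclo[5.4.0.0^{2,8}]undec-9-en-4-yl 3-methylbutanoate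
Conditions: 26 (1.05 equiv), pyridine, CH2Cl2, −30 to 0 °C
Reagents that add atoms: none
Why: Kinetic acylation: the C-4 hydroxyl is the only equatorial one that is not neopentyl, whereas C-3 OH is next to quaternary C-2 and C-5 OH is axial and next to the gem-dimethyl carbon.

Step 15
Reactants: 27 (C-4 isovalerate); 28 angelic acid [(2Z)-2-methylbut-2-enoic acid]
Product: 30 target, [(1R,2R,3S,4S,5S,7S,8R)-5-hydroxy-2,6,6,9-tetramethyl-4-(3-methylbutanoyloxy)-11-oxotricyclo[5.4.0.0^{2,8}]undec-9-en-3-yl] (2Z)-2-methylbut-2-enoate, via mixed anhydride 29 (not isolated)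
Conditions: 28, 2,4,6-trichlorobenzoyl chloride, Et3N, toluene, rt; then 27, 80 °C
Reagents that add atoms: none
Why: Yamaguchi-type esterification through the mixed trichlorobenzoic anhydride acylates hindered alcohols without DMAP and keeps the Z geometry of the angelate, and the equatorial C-3 OH reacts before the axial, more hindered C-5 OH.

**Compound list**
1 | (R)-citronellic acid | OC(=O)C[C@H](C)CCC=C(C)C | starting material
2 | (3R)-3,7-dimethyloct-6-enoyl chloride | ClC(=O)C[C@H](C)CCC=C(C)C | intermediate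
3 | 1-[(3R)-3,7-dimethyloct-6-enoyl]pyrrolidine | O=C(C[C@H](C)CCC=C(C)C)N1CCCC1 | intermediate
4 | (4R)-4-methyl-6-oxo-6-(pyrrolidin-1-yl)hexanal | O=C(C[C@H](C)CCC=O)N1CCCC1 | intermediate
5 | 2-(triphenylphosphoranylidene)propanal | CC(C=O)=P(c1ccccc1)(c1ccccc1)c1ccccc1 | starting material
6 | (2S,4R)-2-(anilinooxy)-4-methyl-6-oxo-6-(pyrrolidin-1-yl)hexanal | O=C(C[C@H](C)C[C@H](ONc1ccccc1)C=O)N1CCCC1 | intermediate
7 | (2E,4S,6R)-4-(anilinooxy)-2,6-dimethyl-8-oxo-8-(pyrrolidin-1-yl)oct-2-enal | O=C(C[C@H](C)C[C@H](ONc1ccccc1)/C=C(\C)C=O)N1CCCC1 | intermediate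
8 | (2E,4S,6R)-4-hydroxy-2,6-dimethyl-8-oxo-8-(pyrrolidin-1-yl)oct-2-enal | O=C(C[C@H](C)C[C@H](O)/C=C(\C)C=O)N1CCCC1 | intermediate
9 | (2E,4S,6R)-2,6-dimethyl-8-oxo-8-(pyrrolidin-1-yl)-4-(triethylsilyloxy)oct-2-enal | O=C(C[C@H](C)C[C@H](O[Si](CC)(CC)CC)/C=C(\C)C=O)N1CCCC1 | intermediate
10 | 2-(tert-butyldimethylsilyloxy)-N-methoxy-N-methylacetamide | CON(C)C(=O)CO[Si](C)(C)C(C)(C)C | starting material
11 | isopropenylmagnesium bromide | CC(=C)[Mg]Br | starting material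
12 | 1-(tert-butyldimethylsilyloxy)-3-methylbut-3-en-2-one | CC(=C)C(=O)CO[Si](C)(C)C(C)(C)C | intermediate
13 | 1-[(3R,5S,6E,8S,9R)-9-(tert-butyldimethylsilyloxy)-8-hydroxy-3,7,11-trimethyl-10-oxo-5-(triethylsilyloxy)dodeca-6,11-dienoyl]pyrrolidine | O=C(C[C@H](C)C[C@H](O[Si](CC)(CC)CC)/C=C(\C)[C@H](O)[C@@H](O[Si](C)(C)C(C)(C)C)C(=O)C(C)=C)N1CCCC1 | intermediate
14 | 1-[(3R,5S,6E,8S,9S,10S)-9-(tert-butyldimethylsilyloxy)-8,10-dihydroxy-3,7,11-trimethyl-5-(triethylsilyloxy)dodeca-6,11-dienoyl]pyrrolidine | O=C(C[C@H](C)C[C@H](O[Si](CC)(CC)CC)/C=C(\C)[C@H](O)[C@@H](O[Si](C)(C)C(C)(C)C)[C@@H](O)C(C)=C)N1CCCC1 | intermediate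
15 | 1-[(3R,5S,6E,8S,9S,10S)-8,9,10-tris(tert-butyldimethylsilyloxy)-3,7,11-trimethyl-5-(triethylsilyloxy)dodeca-6,11-dienoyl]pyrrolidine | O=C(C[C@H](C)C[C@H](O[Si](CC)(CC)CC)/C=C(\C)[C@H](O[Si](C)(C)C(C)(C)C)[C@@H](O[Si](C)(C)C(C)(C)C)[C@@H](O[Si](C)(C)C(C)(C)C)C(C)=C)N1CCCC1 | intermediate
16 | keteniminium triflate derived from 15 (C-1=C-2 ketene iminium of the pyrrolidine) | C(=C=[N+]1CCCC1)[C@H](C)C[C@H](O[Si](CC)(CC)CC)/C=C(\C)[C@H](O[Si](C)(C)C(C)(C)C)[C@@H](O[Si](C)(C)C(C)(C)C)[C@@H](O[Si](C)(C)C(C)(C)C)C(C)=C.[O-]S(=O)(=O)C(F)(F)F | intermediate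
17 | cyclobutaniminium triflate (pyrrolidinium-ylidene analogue of 18) | C=C(C)[C@H](O[Si](C)(C)C(C)(C)C)[C@H](O[Si](C)(C)C(C)(C)C)[C@@H](O[Si](C)(C)C(C)(C)C)[C@@]1(C)[C@@H]2[C@@H](O[Si](CC)(CC)CC)C[C@@H](C)[C@H]1C2=[N+]1CCCC1.[O-]S(=O)(=O)C(F)(F)F | intermediate
18 | (1R,2S,4R,5R,7R)-4,7-dimethyl-2-(triethylsilyloxy)-7-[(1S,2S,3S)-1,2,3-tris(tert-butyldimethylsilyloxy)-4-methylpent-4-en-1-yl]bicyclo[3.1.1]heptan-6-one | C=C(C)[C@H](O[Si](C)(C)C(C)(C)C)[C@H](O[Si](C)(C)C(C)(C)C)[C@@H](O[Si](C)(C)C(C)(C)C)[C@@]1(C)[C@@H]2[C@@H](O[Si](CC)(CC)CC)C[C@@H](C)[C@H]1C2=O | intermediate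
19 | N-tosylhydrazone of 18 (C=N geometry not defined) | C=C(C)[C@H](O[Si](C)(C)C(C)(C)C)[C@H](O[Si](C)(C)C(C)(C)C)[C@@H](O[Si](C)(C)C(C)(C)C)[C@@]1(C)[C@@H]2[C@@H](O[Si](CC)(CC)CC)C[C@@H](C)[C@H]1C2=NNS(=O)(=O)c1ccc(C)cc1 | intermediate
20 | 7-(2-tosylhydrazinyl) derivative of 21 (cyclised sulfonylhydrazide) | CC(C)(C)[Si](C)(C)O[C@@H]1[C@@H](O[Si](C)(C)C(C)(C)C)[C@@H](O[Si](C)(C)C(C)(C)C)C(C)(C)[C@]2(NNS(=O)(=O)c4ccc(C)cc4)[C@H]3[C@@H](O[Si](CC)(CC)CC)C[C@@H](C)[C@@H]2[C@@]13C | intermediate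
21 | (1R,2R,3S,4S,5S,7S,8S,9R,11S)-3,4,5-tris(tert-butyldimethylsilyloxy)-2,6,6,9-tetramethyl-11-(triethylsilyloxy)tricyclo[5.4.0.0^{2,8}]undecane | CC(C)(C)[Si](C)(C)O[C@@H]1[C@@H](O[Si](C)(C)C(C)(C)C)[C@@H](O[Si](C)(C)C(C)(C)C)C(C)(C)[C@@H]2[C@H]3[C@@H](O[Si](CC)(CC)CC)C[C@@H](C)[C@@H]2[C@@]13C | intermediate
22 | (11S)-11-alcohol from 21 (TES removed) | CC(C)(C)[Si](C)(C)O[C@@H]1[C@@H](O[Si](C)(C)C(C)(C)C)[C@@H](O[Si](C)(C)C(C)(C)C)C(C)(C)[C@@H]2[C@H]3[C@@H](O)C[C@@H](C)[C@@H]2[C@@]13C | intermediate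
23 | (1R,2R,3S,4S,5S,7S,8S,9R)-3,4,5-tris(tert-butyldimethylsilyloxy)-2,6,6,9-tetramethyltricyclo[5.4.0.0^{2,8}]undecan-11-one | CC(C)(C)[Si](C)(C)O[C@@H]1[C@@H](O[Si](C)(C)C(C)(C)C)[C@@H](O[Si](C)(C)C(C)(C)C)C(C)(C)[C@@H]2[C@H]3C(=O)C[C@@H](C)[C@@H]2[C@@]13C | intermediate
24 | (1R,2R,3S,4S,5S,7S,8R)-3,4,5-tris(tert-butyldimethylsilyloxy)-2,6,6,9-tetramethyltricyclo[5.4.0.0^{2,8}]undec-9-en-11-one | CC(C)(C)[Si](C)(C)O[C@@H]1[C@@H](O[Si](C)(C)C(C)(C)C)[C@@H](O[Si](C)(C)C(C)(C)C)C(C)(C)[C@@H]2[C@H]3C(=O)C=C(C)[C@@H]2[C@@]13C | intermediate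
25 | (1R,2R,3S,4S,5S,7S,8R)-3,4,5-trihydroxy-2,6,6,9-tetramethyltricyclo[5.4.0.0^{2,8}]undec-9-en-11-one | O[C@@H]1[C@@H](O)[C@@H](O)C(C)(C)[C@@H]2[C@H]3C(=O)C=C(C)[C@@H]2[C@@]13C | intermediate
26 | 3-methylbutanoyl chloride | CC(C)CC(Cl)=O | starting material
27 | (1R,2R,3S,4S,5S,7S,8R)-3,5-dihydroxy-2,6,6,9-tetramethyl-11-oxotricyclo[5.4.0.0^{2,8}]undec-9-en-4-yl 3-methylbutanoate | O[C@@H]1[C@@H](OC(=O)CC(C)C)[C@@H](O)C(C)(C)[C@@H]2[C@H]3C(=O)C=C(C)[C@@H]2[C@@]13C | intermediate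
28 | angelic acid | C/C=C(/C)C(O)=O | starting material
29 | angelic 2,4,6-trichlorobenzoic anhydride | C/C=C(/C)C(=O)OC(=O)c1c(Cl)cc(Cl)cc1Cl | intermediate
30 | [(1R,2R,3S,4S,5S,7S,8R)-5-hydroxy-2,6,6,9-tetramethyl-4-(3-methylbutanoyloxy)-11-oxotricyclo[5.4.0.0^{2,8}]undec-9-en-3-yl] (2Z)-2-methylbut-2-enoate | C/C=C(/C)C(=O)O[C@@H]1[C@@H](OC(=O)CC(C)C)[C@@H](O)C(C)(C)[C@@H]2[C@H]3C(=O)C=C(C)[C@@H]2[C@@]13C | target

**Totals and risks**

Total step count: 15. Longest linear sequence: 14 (steps 1–5 and 7–15; step 6 is a one-step side branch).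

Most likely to fail:

1. Step 11 (radical closure of the seven-membered ring). The hindered tertiary radical may be reduced before it adds, or the addition to C=N may revert. Fallback, from 18 back to 21: condense 18 with 1-amino-2-phenylaziridine to the N-aziridinylimine F8 and run the same Fe–H initiated cyclisation. Here the adduct aminyl radical fragments irreversibly (styrene and N2 are lost) to the C-7 radical, which takes a hydrogen atom to give 21, so no reduction/elimination sequence on nitrogen is needed.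

2. Step 10 (keteniminium [2+2]). The alkene is flanked by two silyloxy-bearing carbons, the cationic pathway could erode the alkene geometry, and Tf2O may attack silyl ethers. Fallback, from 15 back to 18: reduce the amide with Cp2Zr(H)Cl to the aldehyde F4, oxidise (NaClO2, NaH2PO4, 2-methylbut-2-ene) to the acid F5, convert it with 1-chloro-N,N,2-trimethylprop-1-en-1-amine to the acid chloride F6, and dehydrochlorinate with Et3N in refluxing toluene (EtAlCl2 added if needed) to the ketene F7, which undergoes the neutral, concerted ketene–alkene [2+2] to 18.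

3. Step 7 (reagent-controlled aldol with an α-silyloxy enone ketone; enantioselectivity uncertain). Fallback, from 9 back to 13: Evans glycolate aldol of 9 with (R)-4-benzyl-3-[(tert-butyldimethylsilyloxy)acetyl]oxazolidin-2-one F1 (from (R)-4-benzyloxazolidin-2-one and the silyloxyacetyl chloride) using Bu2BOTf and Et3N gives the syn imide adduct F2. Transamination with MeNHOMe·HCl/AlMe3 gives the Weinreb amide F3, and isopropenylmagnesium bromide 11 converts F3 into 13.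

Further compounds
F1 | step 7 | (R)-4-benzyl-3-[(tert-butyldimethylsilyloxy)acetyl]oxazolidin-2-one | O=C1OC[C@@H](Cc2ccccc2)N1C(=O)CO[Si](C)(C)C(C)(C)C
F2 | step 7 | Evans syn-aldol imide (2R,3S adduct of F1 with 9) | O=C(C[C@H](C)C[C@H](O[Si](CC)(CC)CC)/C=C(\C)[C@H](O)[C@@H](O[Si](C)(C)C(C)(C)C)C(=O)N3[C@H](Cc2ccccc2)COC3=O)N1CCCC1
F3 | step 7 | Weinreb amide from F2 | O=C(C[C@H](C)C[C@H](O[Si](CC)(CC)CC)/C=C(\C)[C@H](O)[C@@H](O[Si](C)(C)C(C)(C)C)C(=O)N(C)OC)N1CCCC1
F4 | step 10 | (3R,5S,6E,8S,9S,10S)-8,9,10-tris(tert-butyldimethylsilyloxy)-3,7,11-trimethyl-5-(triethylsilyloxy)dodeca-6,11-dienal | O=CC[C@H](C)C[C@H](O[Si](CC)(CC)CC)/C=C(\C)[C@H](O[Si](C)(C)C(C)(C)C)[C@@H](O[Si](C)(C)C(C)(C)C)[C@@H](O[Si](C)(C)C(C)(C)C)C(C)=C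
F5 | step 10 | corresponding dodeca-6,11-dienoic acid | OC(=O)C[C@H](C)C[C@H](O[Si](CC)(CC)CC)/C=C(\C)[C@H](O[Si](C)(C)C(C)(C)C)[C@@H](O[Si](C)(C)C(C)(C)C)[C@@H](O[Si](C)(C)C(C)(C)C)C(C)=C
F6 | step 10 | corresponding acid chloride | ClC(=O)C[C@H](C)C[C@H](O[Si](CC)(CC)CC)/C=C(\C)[C@H](O[Si](C)(C)C(C)(C)C)[C@@H](O[Si](C)(C)C(C)(C)C)[C@@H](O[Si](C)(C)C(C)(C)C)C(C)=C
F7 | step 10 | corresponding ketene | O=C=C[C@H](C)C[C@H](O[Si](CC)(CC)CC)/C=C(\C)[C@H](O[Si](C)(C)C(C)(C)C)[C@@H](O[Si](C)(C)C(C)(C)C)[C@@H](O[Si](C)(C)C(C)(C)C)C(C)=C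
F8 | step 11 | N-(2-phenylaziridin-1-yl)imine of 18 | C=C(C)[C@H](O[Si](C)(C)C(C)(C)C)[C@H](O[Si](C)(C)C(C)(C)C)[C@@H](O[Si](C)(C)C(C)(C)C)[C@@]1(C)[C@@H]2[C@@H](O[Si](CC)(CC)CC)C[C@@H](C)[C@H]1C2=NN3CC3c4ccccc4
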